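## Plan

1. **Numbering and enabling feature.** The carbocycle is C1 (CH bearing the methacrylate), C2, C3 (tertiary carbinol), C4, C5, C6, C7 (methyl-bearing ether carbon), C8, C9, C10. The lactone is C9–C10=C11–C12(=O)–O. C13 is the CH2OAc carbon on C11, and O1, O3 and O13 sit on C1, C3 and C13. The ring formed by the bridge oxygen and C4–C7 is a 2-alkyl-5-methylfuran that has gained H at C6 and C8 at C7. The exocyclic C8=C9 alkene of the ylidene butenolide lies four atoms (C3, C2, C1, C10) from C4, so the furan and this alkene are the diene and dienophile of an intramolecular [4+2] addition.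
2. **Retrosynthesis.** Both esters are removed. A sacrificial C4–C9 bond is redrawn, adding H at C5 and Cl at C8, which gives an oxanorbornane. H2 is taken off C5–C6. C7–C8 and C4–C9 are cut (retro-Diels–Alder), then C1–C10 (Ni/Cr coupling), then C8–C9 and C11–C13 (two formylations of tetronic acid), and finally C2–C3 (allylation of 2-acetyl-5-methylfuran).
3. **Forward order.** A furan aldehyde and a ready-made butenolide ring are joined at C1–C10. One cycloaddition then closes the oxanorbornene and cyclohexane ring A together. Saturation and heterolysis of C4–C9 merge these two rings into the oxygen-bridged ten-membered ring, and two acylations finish the synthesis.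
4. **Stereochemistry.** C3 comes from a catalytic enantioselective allylboration. C1 comes from a ligand-controlled Ni/Cr addition that places O1 and O3 syn. C7 comes from the furan face attacked in the cycloaddition, which C1 and C3 dictate through a phenylboronate bridge across O1 and O3. C4, C8 and C9 are transient.
5. **Two design points.** Chlorine is the C8 leaving group because an alkenyl chloride survives the Ni/Cr coupling, so it can be installed before the halogen-sensitive furan is present. The boronate is needed because the required furan face places O1 and O3 axial in the exo chair.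

Key step: step 12

Assumption: the enantiomers of the allylboration catalyst (step 1) and of the sulfonamide ligand (step 9) are taken to be those that attack the stated carbonyl faces.

## Route

Step 1
Reactants: 1 2-acetyl-5-methylfuran; 2 allylboronic acid pinacol ester
Product: 3 (R)-2-(5-methylfuran-2-yl)pent-4-en-2-ol
Conditions: valine-derived aminophenol catalyst (2.5 mol %), NaOtBu (cat.), MeOH (1.3 equiv), toluene, 4 °C
Reagents that add atoms: none
Why: Catalytic enantioselective allylboration of a heteroaryl methyl ketone, in which the aminophenol-bound allylboron species delivers allyl through a closed six-membered transition state to the Re face of the ketone and so sets C3 as R.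

Step 2
Reactants: 3 (R)-2-(5-methylfuran-2-yl)pent-4-en-2-ol
Product: 4 (R)-trimethyl{[2-(5-methylfuran-2-yl)pent-4-en-2-yl]oxy}silane
Conditions: TMSOTf, 2,6-lutidine, CH2Cl2, −78 °C
Reagents that add atoms: trimethylsilyl triflate, C[Si](C)(C)OS(=O)(=O)C(F)(F)F
Why: Silylation of a tertiary alcohol with a silyl triflate and a hindered base keeps the acid-labile furyl carbinol from ionising, and a tertiary TMS ether is about as robust as a primary TES ether yet can later be removed beside a primary TBS ether.

Step 3
Reactants: 4 (R)-trimethyl{[2-(5-methylfuran-2-yl)pent-4-en-2-yl]oxy}silane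
Product: 5 (R)-3-(5-methylfuran-2-yl)-3-(trimethylsilyloxy)butanal
Conditions: OsO4 (2 mol %), NaIO4, 2,6-lutidine, dioxane–H2O, rt
Reagents that add atoms: sodium periodate, [Na+].[O-]I(=O)(=O)=O
Why: Lemieux–Johnson cleavage, in which OsO4 dihydroxylates the monosubstituted alkene much faster than it attacks the aromatic furan, periodate cleaves the diol, and the lutidine buffer leaves C3 and its silyl ether untouched.

Step 4
Reactants: 6 tetronic acid
Product: 7 4-bromo-2-oxo-2,5-dihydrofuran-3-carbaldehyde
Conditions: (COBr)2 (2.5 equiv), DMF (3 equiv), CH2Cl2, 0 to 40 °C; aq. NaOAc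
Reagents that add atoms: oxalyl bromide, O=C(Br)C(=O)Br; N,N-dimethylformamide, CN(C)C=O; water, O
Why: Vilsmeier–Haack–Arnold haloformylation of a cyclic 1,3-dicarbonyl compound (as known for 4-hydroxycoumarin), in which the bromoiminium salt formylates the nucleophilic C11 and a second equivalent turns the vinylogous acid OH at C10 into bromide, installing C13 and the coupling handle together.

Step 5
Reactants: 7 4-bromo-2-oxo-2,5-dihydrofuran-3-carbaldehyde
Product: 8 4-bromo-3-(hydroxymethyl)furan-2(5H)-one
Conditions: NaBH4, CeCl3·7H2O, MeOH–CH2Cl2, −78 °C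
Reagents that add atoms: none
Why: Luche reduction, in which the hard cerium-modified borohydride adds 1,2 to the aldehyde and leaves the beta-bromo enoate and the lactone alone.

Step 6
Reactants: 8 4-bromo-3-(hydroxymethyl)furan-2(5H)-one
Product: 9 4-bromo-3-[(tert-butyldimethylsilyloxy)methyl]furan-2(5H)-one
Conditions: TBSOTf, 2,6-lutidine, CH2Cl2, −78 °C
Reagents that add atoms: tert-butyldimethylsilyl triflate, CC(C)(C)[Si](C)(C)OS(=O)(=O)C(F)(F)F
Why: Silyl triflate protection with a non-nucleophilic base, chosen because imidazole or DMAP could displace the vinylogous acyl bromide at C10.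

Step 7
Reactants: 9 4-bromo-3-[(tert-butyldimethylsilyloxy)methyl]furan-2(5H)-one
Product: 10 (Z)-4-bromo-3-[(tert-butyldimethylsilyloxy)methyl]-5-(hydroxymethylidene)furan-2(5H)-one
Conditions: LiHMDS (2.2 equiv), THF, −78 °C; HCO2Et; AcOH quench
Reagents that add atoms: ethyl formate, CCOC=O
Why: Vinylogous Claisen-type formylation, in which the butenolide is deprotonated at its only acidic position C9 to the 2-oxidofuran, the alpha carbon C11 is blocked so C9 attacks the formate, and the product is drained as its stabilised enolate (hence two equivalents of base).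

Step 8
Reactants: 10 (Z)-4-bromo-3-[(tert-butyldimethylsilyloxy)methyl]-5-(hydroxymethylidene)furan-2(5H)-one
Product: 11 (Z)-4-bromo-5-(chloromethylidene)-3-[(tert-butyldimethylsilyloxy)methyl]furan-2(5H)-one
Conditions: (COCl)2, DMF (cat.), CH2Cl2, 0 °C
Reagents that add atoms: oxalyl chloride, O=C(Cl)C(=O)Cl
Why: Chlorination of a doubly vinylogous carboxylic acid by the Vilsmeier reagent (the reaction that turns tetronic acids into 4-halobutenolides), in which reversible addition–elimination should settle on the Z isomer with chlorine next to the ring oxygen and away from the C10 bromine.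

Step 9
Reactants: 5 (R)-3-(5-methylfuran-2-yl)-3-(trimethylsilyloxy)butanal; 11 (Z)-4-bromo-5-(chloromethylidene)-3-[(tert-butyldimethylsilyloxy)methyl]furan-2(5H)-one
Product: 12 (Z)-5-(chloromethylidene)-4-[(1S,3R)-1-hydroxy-3-(5-methylfuran-2-yl)-3-(trimethylsilyloxy)butyl]-3-[(tert-butyldimethylsilyloxy)methyl]furan-2(5H)-one
Conditions: CrCl2 (3 equiv), NiCl2 (2 mol %), N-[2-(4-isopropyl-4,5-dihydrooxazol-2-yl)-6-methoxyphenyl]methanesulfonamide (one enantiomer, 3.3 equiv), Et3N, THF, rt
Reagents that add atoms: none
Why: Nozaki–Hiyama–Kishi coupling, in which zerovalent nickel inserts into the activated C10–Br bond but not into the alkenyl chloride, the derived alkenylchromium species adds only to the aldehyde, and the chromium-bound chiral sulfonamide directs it to the Re face, setting C1 as S with O1 and O3 syn.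

Step 10
Reactants: 12 the C1 carbinol with O3-TMS ether
Product: 13 (Z)-5-(chloromethylidene)-4-[(1S,3R)-1,3-dihydroxy-3-(5-methylfuran-2-yl)butyl]-3-[(tert-butyldimethylsilyloxy)methyl]furan-2(5H)-one
Conditions: Et3N·3HF, THF, 0 °C
Reagents that add atoms: none
Why: Fluoride desilylation under nearly neutral conditions, in which the TMS ether reacts far faster than the primary TBS ether and the furyl carbinol cannot ionise.

Step 11
Reactants: 13 the syn-1,3-diol
Product: 14 O1,O3-phenylboronate of 13 (2-phenyl-1,3,2-dioxaborinane carrying the butenolide on C1 and, on C3, methyl and 5-methylfuran-2-yl; C1 S, C3 R)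
Conditions: PhB(OH)2, 4 Å MS, toluene, rt
Reagents that add atoms: phenylboronic acid, OB(O)c1ccccc1
Why: Condensation of a 1,3-diol with a boronic acid to a six-membered boronic ester, driven by removal of water and touching no stereocentre.

Step 12
Reactants: 14 O1,O3-phenylboronate of 13
Product: 15 exo-fused oxanorbornene cycloadduct (new bonds C7–C8 and C4–C9; C10 exo, lactone O and Cl endo; C7 S; O1 and O3 axial on ring A and bridged by B–Ph)
Conditions: toluene (0.01 M), BHT, 4 Å MS, sealed tube, 120 °C
Reagents that add atoms: none
Why: Proposed new method: a concerted, suprafacial [4+2] cycloaddition with the furan (C4–C7) as diene and the exocyclic C8=C9 bond of the chloromethylene butenolide as dienophile forms C7–C8 and C4–C9; the closest known reactions are the intramolecular Diels–Alder reaction of 2,5-dialkylfurans through four-atom tethers and the Diels–Alder addition of dienes to the exocyclic alkene of gamma-methylene butenolides, which have not been combined. The oxanorbornene ring (C4, C5, C6, C7, C8, C9, bridged by O) closes by the cycloaddition itself, and cyclohexane ring A (C4, C3, C2, C1, C10, C9) closes through the tether, whose length forces C4 onto C9, in the usual tether-exo mode through a chair. C4 and C7 are fixed by the furan face attacked, C9 by the exo mode (C10 syn to the oxygen bridge, lactone O endo) and C8 by retention of the Z geometry (Cl endo, cis to the lactone O). The step needs the face that makes C7 S relative to C1 and C3; in the exo chair that face places O1 and O3 axial on the side of the lactone oxygen with the C3 methyl equatorial, so bulky open-chain ethers would choose the other face. The planar boronate bridges O1 and O3 only when both are axial (a 2,4-dioxa-3-borabicyclo[3.3.1]nonane), so the wanted face keeps the chair while the other would need a boat, and boron carries no inward substituent that could clash with the axial lactone oxygen. The tetrasubstituted C10=C11 bond should not compete, because its adduct would hold four contiguous fully substituted carbons and furan additions are reversible, and the chlorine helps the equilibrium because a halogen is better placed on sp3 than on sp2 carbon.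

Step 13
Reactants: 15 exo-fused oxanorbornene cycloadduct
Product: 17 saturated oxanorbornane diol (C5–C6 single bond; O1–H and O3–H free; C8–Cl endo), via saturated phenylboronate 16 (not isolated)
Conditions: 2-nitrobenzenesulfonylhydrazide, Et3N, CH2Cl2, rt; then pinacol, rt
Reagents that add atoms: none
Why: Diimide reduction, in which the strained unhindered C5=C6 bond takes up hydrogen while the tetrasubstituted electron-poor C10=C11 bond, the C–Cl bond and the boronate are inert, so cycloreversion is ruled out before transesterification with pinacol removes the template.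

Step 14
Reactants: 17 saturated oxanorbornane diol
Product: 20 bridged dienol ether diol (ten-membered ring; C4=C5 enol ether; C8=C9 ylidene butenolide with C7 cis to C10; O13-TBS), via bis-TMS ether 18 (not isolated), via bis-TMS bridged dienol ether 19 (not isolated)
Conditions: TMSOTf (5 equiv), 2,6-lutidine (8 equiv), CH2Cl2, −78 °C to rt; aq. NaHCO3; crude in THF, Et3N·3HF, 0 °C
Reagents that add atoms: none
Why: Proposed new method: after both hydroxyls are silylated, TMSOTf silylates the lactone carbonyl, the bridge-oxygen lone pair antiperiplanar to C4–C9 pushes, and this bond, nearly parallel to the butenolide pi system, breaks heterolytically into a C4 oxocarbenium ion and a 2-silyloxyfuran; the furan expels the now furfurylic chloride as TMSCl to give the C8=C9 ylidene butenolide, with the nine-membered oxa-ring holding C7 on the C10 side, lutidine removes the only alpha proton available (C5, since C3 is quaternary) to give the C4=C5 enol ether, and relief of the oxanorbornane strain and of the triaxial O1/O3/lactone-O array drives the process; the closest known reaction types are the Grob fragmentation, the Lewis-acid opening of vicinal donor–acceptor cyclobutanes and the reverse of the vinylogous Mukaiyama addition of 2-silyloxyfurans to oxocarbenium ions; no stereocentre is formed, C1, C3 and C7 are untouched, and buffered fluoride then frees O1 and O3 while the primary TBS ether stays.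

Step 15
Reactants: 20 bridged dienol ether diol
Product: 21 O1-methacrylate of 20
Conditions: methacrylic anhydride, Et3N, DMAP (cat.), BHT, CH2Cl2, 0 °C to rt
Reagents that add atoms: methacrylic anhydride, C=C(C)C(=O)OC(=O)C(C)=C
Why: DMAP-catalysed acylation with an anhydride, in which only the secondary O1 reacts because the tertiary O3 is too hindered, and C1 keeps its configuration because its C–O bond is not broken.

Step 16
Reactants: 21 O1-methacrylate of 20
Product: 22 O1-methacrylate with free C13 hydroxymethyl group
Conditions: Et3N·3HF, MeCN, rt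
Reagents that add atoms: none
Why: Fluoride cleavage of a primary TBS ether with a nearly neutral HF source, which spares the acid-labile enol ether, the base-labile ylidene butenolide and the methacrylate.

Step 17
Reactants: 22 O1-methacrylate with free C13 hydroxymethyl group
Product: 23 CNP0394509.2
Conditions: Ac2O, pyridine, DMAP (cat.), CH2Cl2, 0 °C
Reagents that add atoms: acetic anhydride, CC(=O)OC(C)=O
Why: Acetylation of the primary allylic alcohol under mild base catalysis, in which the tertiary C3 hydroxyl stays free.

## Compound list

1 | 2-acetyl-5-methylfuran | CC(=O)c1ccc(C)o1 | starting material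
2 | allylboronic acid pinacol ester | C=CCB1OC(C)(C)C(C)(C)O1 | starting material
3 | (R)-2-(5-methylfuran-2-yl)pent-4-en-2-ol | C=CC[C@@](C)(O)c1ccc(C)o1 | intermediate
4 | TMS ether of 3 | C=CC[C@@](C)(O[Si](C)(C)C)c1ccc(C)o1 | intermediate
5 | (R)-3-(5-methylfuran-2-yl)-3-(trimethylsilyloxy)butanal | O=CC[C@@](C)(O[Si](C)(C)C)c1ccc(C)o1 | intermediate
6 | tetronic acid | OC1=CC(=O)OC1 | starting material
7 | 4-bromo-2-oxo-2,5-dihydrofuran-3-carbaldehyde | O=CC1=C(Br)COC1=O | intermediate
8 | 4-bromo-3-(hydroxymethyl)furan-2(5H)-one | OCC1=C(Br)COC1=O | intermediate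
9 | 4-bromo-3-[(tert-butyldimethylsilyloxy)methyl]furan-2(5H)-one | CC(C)(C)[Si](C)(C)OCC1=C(Br)COC1=O | intermediate
10 | (Z)-5-(hydroxymethylidene) derivative of 9 | CC(C)(C)[Si](C)(C)OCC1=C(Br)/C(=C/O)OC1=O | intermediate
11 | (Z)-5-(chloromethylidene) derivative of 9 | CC(C)(C)[Si](C)(C)OCC1=C(Br)/C(=C/Cl)OC1=O | intermediate
12 | coupled (1S,3R) carbinol, O3-TMS, O13-TBS | O[C@H](C1=C(CO[Si](C)(C)C(C)(C)C)C(=O)O/C1=C\Cl)C[C@@](C)(O[Si](C)(C)C)c1ccc(C)o1 | intermediate
13 | (1S,3R) syn-1,3-diol | O[C@H](C1=C(CO[Si](C)(C)C(C)(C)C)C(=O)O/C1=C\Cl)C[C@@](C)(O)c1ccc(C)o1 | intermediate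
14 | O1,O3-phenylboronate of 13 (cycloaddition precursor) | O1[C@H](C2=C(CO[Si](C)(C)C(C)(C)C)C(=O)O/C2=C\Cl)C[C@@](C)(OB1c3ccccc3)c4ccc(C)o4 | intermediate
15 | exo-fused oxanorbornene cycloadduct, phenylboronate | O5[C@H]1C[C@@](C)(OB5c6ccccc6)[C@@]23C=C[C@@](C)([C@@H](Cl)[C@@]24OC(=O)C(CO[Si](C)(C)C(C)(C)C)=C41)O3 | intermediate
16 | saturated phenylboronate | O5[C@H]1C[C@@](C)(OB5c6ccccc6)[C@@]23CC[C@@](C)([C@@H](Cl)[C@@]24OC(=O)C(CO[Si](C)(C)C(C)(C)C)=C41)O3 | intermediate
17 | saturated oxanorbornane diol | O[C@H]1C[C@@](C)(O)[C@@]23CC[C@@](C)([C@@H](Cl)[C@@]24OC(=O)C(CO[Si](C)(C)C(C)(C)C)=C41)O3 | intermediate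
18 | bis-TMS ether of 17 | C[Si](C)(C)O[C@H]1C[C@@](C)(O[Si](C)(C)C)[C@@]23CC[C@@](C)([C@@H](Cl)[C@@]24OC(=O)C(CO[Si](C)(C)C(C)(C)C)=C41)O3 | intermediate
19 | bis-TMS bridged dienol ether | C[Si](C)(C)O[C@H]1C[C@@](C)(O[Si](C)(C)C)C2=CC[C@@](C)(/C=C3/OC(=O)C(CO[Si](C)(C)C(C)(C)C)=C31)O2 | intermediate
20 | bridged dienol ether diol, O13-TBS | O[C@H]1C[C@@](C)(O)C2=CC[C@@](C)(/C=C3/OC(=O)C(CO[Si](C)(C)C(C)(C)C)=C31)O2 | intermediate
21 | O1-methacrylate, O13-TBS | C=C(C)C(=O)O[C@H]1C[C@@](C)(O)C2=CC[C@@](C)(/C=C3/OC(=O)C(CO[Si](C)(C)C(C)(C)C)=C31)O2 | intermediate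
22 | O1-methacrylate, free C13 alcohol | C=C(C)C(=O)O[C@H]1C[C@@](C)(O)C2=CC[C@@](C)(/C=C3/OC(=O)C(CO)=C31)O2 | intermediate
23 | CNP0394509.2 | C=C(C)C(=O)O[C@H]1C[C@@](C)(O)C2=CC[C@@](C)(/C=C3/OC(=O)C(COC(C)=O)=C31)O2 | target

## Step count and risks

- **Total step count:** 17.
- **Longest linear sequence:** 14 steps (steps 4–8, then 9–17, from tetronic acid).

### First risk: step 14

**What may go wrong.** The C4–C9 bond may fail to ionise, or the ion pair may simply reclose. The transient silyloxyfuran may lose the C13 silyloxy group instead of chloride. Rotation about C8–C9 before chloride loss may give the other alkene geometry.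

**Fallback (known chemistry, from 15, back at 21).** The ether-oxygen push is replaced by an alkoxide push in a classical Grob–Wharton fragmentation of the same bond. Radical dechlorination of 15 (Bu3SnH, AIBN, toluene, 90 °C) would give the C8-dechlorinated cycloadduct F1. Exo-selective hydroboration and oxidation (BH3·THF; NaBO3·4H2O), which also destroys the phenylboronate, would give the C5-exo alcohol F2. Its C6 regioisomer cannot fragment and would be separated. The accessible exo hydroxyl would be mesylated selectively (MsCl, Et3N, −20 °C) to the C5-exo mesylate F3, whose C5–O bond is antiperiplanar to C4–C9. LiOH would open the lactone, and the C9 alkoxide would then fragment to the C9 ketone and the C4=C5 enol ether, giving the ten-membered keto acid F4. Methacrylic anhydride, Et3N and DMAP would esterify O1 and acylate the 5-hydroxybutenolide form of F4. That acylated form loses carboxylic acid to give the ylidene butenolide, which is 21.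

### Second risk: step 12

**What may go wrong.** The furan–adduct equilibrium may be unfavourable. The tether-endo mode or a boat tether may compete, which would attack the wrong furan face. The boron template may be lost by hydrolysis at high temperature.

**Fallback (known chemistry, from 12, back at 20).** The furan is used as a masked 1,4-diketone instead of a diene. Oxidative opening of the 2,5-dialkylfuran of 12 (mCPBA, CH2Cl2, 0 °C) would give the Z-enedione F5. SmI2 (THF–MeOH) would first saturate it to the 1,4-diketone F6. It would then couple the less hindered C7 ketyl with C8 of the chloromethylene butenolide, a ketyl–olefin coupling followed by beta-loss of chloride. This closes the ring as the macrocyclic gamma-hydroxy ketone F7. PPTS with molecular sieves would add the C7 hydroxyl to the C4 ketone and dehydrate the hemiketal towards C5, giving the O3-TMS dienol ether F8. Et3N·3HF would then give 20. In this variant C7 depends only on the conformation of the ring-closing transition state, so epimers might have to be separated.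

### Third risk: step 9

**What may go wrong.** Facial selectivity at the aldehyde may be poor, because ligand control is untested for a fully substituted alkenyl bromide, and oxidative addition may be slow.

**Fallback (from 5 and 11, back at 12).** Stereocontrol is moved from C–C bond formation to a reduction. A ligand-free coupling (CrCl2, NiCl2, DMF) would give 12 together with its C1 epimer F9. Dess–Martin periodinane would converge both on the C1 ketone F10. A Corey–Bakshi–Shibata reduction (the Me-CBS oxazaborolidine enantiomer matched to the S carbinol, BH3·SMe2, −40 °C) would then return 12 under reagent control.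

## Further compounds

F1 | step 14 | C8-dechlorinated cycloadduct, phenylboronate | O5[C@H]1C[C@@](C)(OB5c6ccccc6)[C@@]23C=C[C@@](C)(C[C@@]24OC(=O)C(CO[Si](C)(C)C(C)(C)C)=C41)O3
F2 | step 14 | C5-exo alcohol (O1, O3, O5 free) | O[C@H]1C[C@@](C)(O)[C@@]23[C@H](O)C[C@@](C)(C[C@@]24OC(=O)C(CO[Si](C)(C)C(C)(C)C)=C41)O3
F3 | step 14 | C5-exo mesylate | O[C@H]1C[C@@](C)(O)[C@@]23[C@H](OS(C)(=O)=O)C[C@@](C)(C[C@@]24OC(=O)C(CO[Si](C)(C)C(C)(C)C)=C41)O3
F4 | step 14 | ten-membered keto acid (open form of the 5-hydroxybutenolide) | O[C@H]1C[C@@](C)(O)C2=CC[C@@](C)(CC(=O)/C1=C(/CO[Si](C)(C)C(C)(C)C)C(=O)O)O2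
F5 | step 12 | Z-enedione from 12 | O[C@H](C1=C(CO[Si](C)(C)C(C)(C)C)C(=O)O/C1=C\Cl)C[C@@](C)(O[Si](C)(C)C)C(=O)/C=C\C(C)=O
F6 | step 12 | 1,4-diketone | O[C@H](C1=C(CO[Si](C)(C)C(C)(C)C)C(=O)O/C1=C\Cl)C[C@@](C)(O[Si](C)(C)C)C(=O)CCC(C)=O
F7 | step 12 | macrocyclic gamma-hydroxy ketone | O[C@H]1C[C@@](C)(O[Si](C)(C)C)C(=O)CC[C@](C)(O)/C=C2/OC(=O)C(CO[Si](C)(C)C(C)(C)C)=C21
F8 | step 12 | O3-TMS dienol ether | O[C@H]1C[C@@](C)(O[Si](C)(C)C)C2=CC[C@@](C)(/C=C3/OC(=O)C(CO[Si](C)(C)C(C)(C)C)=C31)O2
F9 | step 9 | C1 epimer of 12 | O[C@@H](C1=C(CO[Si](C)(C)C(C)(C)C)C(=O)O/C1=C\Cl)C[C@@](C)(O[Si](C)(C)C)c1ccc(C)o1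
F10 | step 9 | C1 ketone | O=C(C1=C(CO[Si](C)(C)C(C)(C)C)C(=O)O/C1=C\Cl)C[C@@](C)(O[Si](C)(C)C)c1ccc(C)o1
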